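**Retrosynthetic overview**
1. Target ⇒ acylation of the C8 hydroxyl of germacranolide core 20 with epoxy acid 28 (Sharpless epoxidation; from crotonaldehyde), then global desilylation.
2. Core 20 ⇒ ten-membered (4E,6Z)-dienol 18 + 2-bromoacrylic acid 19: a palladium-catalysed [3+2] lactone annulation makes the C11–C7 bond and the lactone O–C6 bond in one operation.
3. Enabling feature: the lactone ring oxygen sits on C6, allylic to the C4=C5 double bond of the ten-membered ring, and the lactone α-carbon C11 sits on the adjacent C7, next to the C8 oxygen. The lactone is thus the retron of a C4=C5–C6=C7 diene vinylated at C7 and captured at C6 as a π-allyl, with the C8 hydroxyl as directing group.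
4. 18 ⇒ acyclic tetraene 16 by ring-closing metathesis at C6=C7. 16 comes from (R)-epichlorohydrin through ynoate carbocupration (Z-C1=C10), asymmetric propargylation (C2) and carboalumination/Stille coupling (E-C4=C5 diene).
5. Ring order: ten-membered carbocycle (step 13), then the lactone (step 15); the side-chain oxirane is made separately (step 20).

Key step: step 15

Remark: positions are given in germacrane numbering (ring carbons C1–C10 with methyl groups on C4 and C10, lactone carbons C11–C13); the catalyst enantiomer in step 9 and the tartrate in step 20 are those predicted by the accepted stereochemical models for these reactions.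

**Route**

Step 1
Reactants: 1 (R)-epichlorohydrin
Product: 2 (2R)-1-chloro-5-(trimethylsilyl)pent-4-yn-2-ol
Conditions: Me3SiC≡CH, n-BuLi, THF, −78 °C; BF3·OEt2; then 1, −78 °C; H2O
Reagents that add atoms: trimethylsilylacetylene, C#C[Si](C)(C)C
Why: BF3-promoted opening of a terminal epoxide by a lithium acetylide (Yamaguchi–Hirao alkynylation) should occur at the unsubstituted epoxide carbon and leave the C–Cl bond and the stereocentre (future C8) untouched.

Step 2
Reactants: 2 (2R)-1-chloro-5-(trimethylsilyl)pent-4-yn-2-ol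
Product: 4 (3R)-6-(trimethylsilyl)hex-1-en-5-yn-3-ol, via terminal epoxide 3 (not isolated)
Conditions: Me3S+ I− (4 equiv), n-BuLi (3.9 equiv), THF, −10 °C to rt; H2O
Reagents that add atoms: trimethylsulfonium iodide, C[S+](C)C.[I-]
Why: Base closes the chlorohydrin to the epoxide, which dimethylsulfonium methylide opens at CH2, and the resulting sulfonium alkoxide eliminates Me2S (one-carbon homologation of an epoxide to an allylic alcohol) without touching the carbinol stereocentre.

Step 3
Reactants: 4 (3R)-6-(trimethylsilyl)hex-1-en-5-yn-3-ol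
Product: 5 triethyl{[(3R)-6-(trimethylsilyl)hex-1-en-5-yn-3-yl]oxy}silane
Conditions: Et3SiCl, imidazole, CH2Cl2, 0 °C
Reagents that add atoms: chlorotriethylsilane, CC[Si](Cl)(CC)CC
Why: Standard silyl ether formation; triethylsilyl is chosen because it can later be removed in the presence of a tert-butyldimethylsilyl ether.

Step 4
Reactants: 5 triethyl{[(3R)-6-(trimethylsilyl)hex-1-en-5-yn-3-yl]oxy}silane
Product: 6 triethyl{[(3R)-hex-1-en-5-yn-3-yl]oxy}silane
Conditions: K2CO3 (0.2 equiv), MeOH, rt
Reagents that add atoms: none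
Why: Base-mediated methanolysis of the alkynyl C–Si bond (protodesilylation) should be selective over the secondary triethylsilyl ether.

Step 5
Reactants: 6 triethyl{[(3R)-hex-1-en-5-yn-3-yl]oxy}silane
Product: 8 methyl (5R)-5-[(triethylsilyl)oxy]hept-6-en-2-ynoate, via lithium acetylide 7 (not isolated)
Conditions: n-BuLi, THF, −78 °C; ClCO2Me, −78 °C to 0 °C
Reagents that add atoms: methyl chloroformate, COC(=O)Cl
Why: Deprotonation of the terminal alkyne and C-acylation of the acetylide with a chloroformate gives the ynoate without affecting the stereocentre.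

Step 6
Reactants: 8 methyl (5R)-5-[(triethylsilyl)oxy]hept-6-en-2-ynoate
Product: 9 methyl (2Z,5R)-3-methyl-5-[(triethylsilyl)oxy]hepta-2,6-dienoate
Conditions: Me2CuLi (from MeLi and CuI), THF, −78 °C; MeOH, −78 °C
Reagents that add atoms: lithium dimethylcuprate (made in the flask from methyllithium and CuI), [Li+].C[Cu-]C
Why: Syn carbocupration of the ynoate (Gilman conjugate addition) with cold protonation places the new methyl cis to the vinylic hydrogen, so chain and ester end up cis, which fixes the Z geometry of the future C1=C10 bond.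

Step 7
Reactants: 9 methyl (2Z,5R)-3-methyl-5-[(triethylsilyl)oxy]hepta-2,6-dienoate
Product: 10 (2Z,5R)-3-methyl-5-[(triethylsilyl)oxy]hepta-2,6-dien-1-ol
Conditions: i-Bu2AlH (2.2 equiv), CH2Cl2, −78 °C; aqueous potassium sodium tartrate
Reagents that add atoms: none
Why: 1,2-Hydride reduction of the conjugated ester gives the allylic alcohol without changing olefin geometry or the silyl ether.

Step 8
Reactants: 10 (2Z,5R)-3-methyl-5-[(triethylsilyl)oxy]hepta-2,6-dien-1-ol
Product: 11 (2Z,5R)-3-methyl-5-[(triethylsilyl)oxy]hepta-2,6-dienal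
Conditions: MnO2 (excess), CH2Cl2, rt
Reagents that add atoms: none
Why: Heterogeneous, neutral MnO2 oxidation is selective for the primary allylic alcohol and should give the (Z)-enal without isomerisation.

Step 9
Reactants: 11 (2Z,5R)-3-methyl-5-[(triethylsilyl)oxy]hepta-2,6-dienal
Product: 12 (4S,5Z,8R)-6-methyl-8-[(triethylsilyl)oxy]deca-5,9-dien-1-yn-4-ol
Conditions: allenylboronic acid pinacol ester, (S)-TRIP phosphoric acid (10 mol %), 4 Å molecular sieves, toluene, −20 °C
Reagents that add atoms: allenylboronic acid pinacol ester, C=C=CB1OC(C)(C)C(C)(C)O1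
Why: Chiral phosphoric acid-catalysed propargylboration proceeds through a closed six-membered transition state with γ-attack of the allenylboronate, the catalyst selecting the Si face of the aldehyde to set the (S) carbinol (future C2) independently of the remote C8 centre.

Step 10
Reactants: 12 (4S,5Z,8R)-6-methyl-8-[(triethylsilyl)oxy]deca-5,9-dien-1-yn-4-ol
Product: 13 tert-butyl(dimethyl){[(4S,5Z,8R)-6-methyl-8-[(triethylsilyl)oxy]deca-5,9-dien-1-yn-4-yl]oxy}silane
Conditions: t-BuMe2SiCl, imidazole, DMF, rt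
Reagents that add atoms: tert-butyldimethylsilyl chloride, CC(C)(C)[Si](C)(C)Cl
Why: Standard silylation gives the more robust tert-butyldimethylsilyl ether at C2, orthogonal to the triethylsilyl ether at C8.

Step 11
Reactants: 13 tert-butyl(dimethyl){[(4S,5Z,8R)-6-methyl-8-[(triethylsilyl)oxy]deca-5,9-dien-1-yn-4-yl]oxy}silane
Product: 15 tert-butyl{[(1E,4S,5Z,8R)-1-iodo-2,6-dimethyl-8-[(triethylsilyl)oxy]deca-1,5,9-trien-4-yl]oxy}dimethylsilane, via alkenylalane 14 (not isolated)
Conditions: Me3Al (2.5 equiv), Cp2ZrCl2 (0.2 equiv), CH2Cl2, 0 °C to rt; then I2, THF, −30 °C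
Reagents that add atoms: trimethylaluminium, C[Al](C)C; iodine, II
Why: Zirconium-catalysed syn methylalumination of the terminal alkyne (Negishi carboalumination) puts methyl on the internal carbon and aluminium cis to it on the terminal carbon, and iodinolysis with retention gives the (E)-vinyl iodide that defines C4=C5.

Step 12
Reactants: 15 tert-butyl{[(1E,4S,5Z,8R)-1-iodo-2,6-dimethyl-8-[(triethylsilyl)oxy]deca-1,5,9-trien-4-yl]oxy}dimethylsilane
Product: 16 tert-butyl{[(3E,6S,7Z,10R)-4,8-dimethyl-10-[(triethylsilyl)oxy]dodeca-1,3,7,11-tetraen-6-yl]oxy}dimethylsilane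
Conditions: Bu3SnCH=CH2, PdCl2(MeCN)2 (5 mol %), DMF, rt
Reagents that add atoms: tributyl(vinyl)stannane, C=C[Sn](CCCC)(CCCC)CCCC
Why: Stille coupling of the vinyl iodide with a vinylstannane proceeds with retention of olefin geometry to give the terminal (E)-1,3-diene.

Step 13
Reactants: 16 tert-butyl{[(3E,6S,7Z,10R)-4,8-dimethyl-10-[(triethylsilyl)oxy]dodeca-1,3,7,11-tetraen-6-yl]oxy}dimethylsilane
Product: 17 (1E,3Z,5R,7Z,9S)-9-{[tert-butyl(dimethyl)silyl]oxy}-1,7-dimethyl-5-[(triethylsilyl)oxy]cyclodeca-1,3,7-triene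
Conditions: second-generation Grubbs catalyst RuCl2(=CHPh)(H2IMes)(PCy3) (10 mol %), toluene (0.5 mM), 80 °C, slow addition
Reagents that add atoms: none
Why: Ring-closing olefin metathesis of the two terminal vinyl groups expels ethylene and closes the ten-membered ring at C6=C7, the new olefin being expected as the less strained Z isomer, while closure onto the trisubstituted olefins is slow and six-membered ring formation is barred by the E geometry of C4=C5.

Step 14
Reactants: 17 (1E,3Z,5R,7Z,9S)-9-{[tert-butyl(dimethyl)silyl]oxy}-1,7-dimethyl-5-[(triethylsilyl)oxy]cyclodeca-1,3,7-triene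
Product: 18 (1R,2Z,4E,7S,8Z)-7-{[tert-butyl(dimethyl)silyl]oxy}-5,9-dimethylcyclodeca-2,4,8-trien-1-ol
Conditions: PPTS (0.2 equiv), MeOH/CH2Cl2 (1:1), 0 °C
Reagents that add atoms: none
Why: Mild acid-catalysed methanolysis removes the less hindered triethylsilyl ether selectively and frees the C8 hydroxyl needed as directing group in the next step.

Step 15
Reactants: 18 (1R,2Z,4E,7S,8Z)-7-{[tert-butyl(dimethyl)silyl]oxy}-5,9-dimethylcyclodeca-2,4,8-trien-1-ol; 19 2-bromoprop-2-enoic acid
Product: 20 (3aR,4R,6Z,8S,10E,11aR)-8-{[tert-butyl(dimethyl)silyl]oxy}-4-hydroxy-6,10-dimethyl-3-methylidene-3a,4,5,8,9,11a-hexahydrocyclodeca[b]furan-2(3H)-one (the 2α-silyloxy-8β-hydroxy-germacra-1(10)Z,4E,11(13)-trien-12,6α-olide)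
Conditions: 19 (1.5 equiv), Pd(OAc)2 (10 mol %), P(2-furyl)3 (10 mol %), Ag2CO3 (1.2 equiv), BHT, MeCN, 50 °C, dark
Reagents that add atoms: none
Why: Proposed new method: zerovalent palladium inserts into the C–Br bond of 19, and the resulting α-carboxyvinylpalladium species, made cationic by Ag2CO3, binds the C8 hydroxyl and the C6=C7 olefin of 18 and adds syn across it with C11 going to C7 (the disubstituted terminus of the C4=C5–C6=C7 diene), leaving palladium on C6 as the η3-allyl over C6–C5–C4; the pendant carboxylate then attacks C6 and releases zerovalent palladium, so the C11–C7 and lactone O–C6 bonds form in one catalytic turnover. The closest known reaction type is the palladium-catalysed heteroannulation of 1,3-dienes by ortho-iodobenzoic acids and related functionally substituted aryl or vinylic halides (Larock heteroannulation), here extended to 2-bromoacrylic acid as the three-atom partner and to a medium-ring dienol. The one ring closed is the five-membered lactone, a formal [3+2] annulation completed by 5-exo attack of the carboxylate oxygen on the allyl terminus C6 rather than on the tertiary terminus C4, which would give a seven-membered ring. C7 is controlled by hydroxyl-directed delivery of the vinyl group to the olefin face on which the coordinated C8–OH sits (the sense known from metal-directed additions to medium-ring (Z)-allylic alcohols), which places C11 cis to the C8 oxygen; C6 is controlled by backside attack of the carboxylate anti to palladium, which on the (Z)-C6=C7 olefin gives the trans-fused lactone, and the E geometry of C4=C5 is carried over from the allyl. The step needs site selectivity (conjugated diene over the isolated C1=C10 olefin, and C7 over C4), which conjugation and the substitution pattern secure, and anti C–O bond formation, which the hydroxyl- and phosphine-saturated cationic allylpalladium should favour; the product lactone is itself an allylic ester that zerovalent palladium can re-ionise, so a kinetically formed cis-fused isomer can drift to the trans-fused lactone expected to be more stable.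

Step 16
Reactants: 21 (E)-but-2-enal
Product: 22 (Z)-2-iodobut-2-enal
Conditions: I2, K2CO3, DMAP (0.2 equiv), THF/H2O (1:1), rt
Reagents that add atoms: iodine, II
Why: Amine-catalysed α-iodination of the enal (conjugate addition of DMAP, iodination of the enolate, elimination) gives the α-iodoenal with iodine cis to the methyl group.

Step 17
Reactants: 22 (Z)-2-iodobut-2-enal
Product: 23 (Z)-2-iodobut-2-en-1-ol
Conditions: NaBH4, CeCl3·7H2O, MeOH, 0 °C
Reagents that add atoms: none
Why: Luche reduction is 1,2-selective and leaves the vinyl iodide and its geometry intact.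

Step 18
Reactants: 23 (Z)-2-iodobut-2-en-1-ol
Product: 24 tert-butyl{[(2Z)-2-iodobut-2-en-1-yl]oxy}dimethylsilane
Conditions: t-BuMe2SiCl, imidazole, CH2Cl2, rt
Reagents that add atoms: tert-butyldimethylsilyl chloride, CC(C)(C)[Si](C)(C)Cl
Why: Standard silylation of the primary alcohol.

Step 19
Reactants: 24 tert-butyl{[(2Z)-2-iodobut-2-en-1-yl]oxy}dimethylsilane
Product: 25 (2E)-2-({[tert-butyl(dimethyl)silyl]oxy}methyl)but-2-en-1-ol
Conditions: Bu3SnCH2OH, Pd(PPh3)4 (5 mol %), 1,4-dioxane, 90 °C
Reagents that add atoms: (tributylstannyl)methanol, OC[Sn](CCCC)(CCCC)CCCC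
Why: Stille coupling of the vinyl iodide with (tributylstannyl)methanol (hydroxymethylation) occurs with retention, so the new hydroxymethyl group is cis to the methyl group.

Step 20
Reactants: 25 (2E)-2-({[tert-butyl(dimethyl)silyl]oxy}methyl)but-2-en-1-ol
Product: 26 [(2R,3R)-2-({[tert-butyl(dimethyl)silyl]oxy}methyl)-3-methyloxiran-2-yl]methanol
Conditions: Ti(OiPr)4 (10 mol %), L-(+)-diethyl tartrate (12 mol %), t-BuOOH, 4 Å molecular sieves, CH2Cl2, −20 °C
Reagents that add atoms: tert-butyl hydroperoxide, CC(C)(C)OO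
Why: Sharpless asymmetric epoxidation of the allylic alcohol, with L-(+)-diethyl tartrate selecting the olefin face, sets both oxirane stereocentres (2R,3R) in one syn oxygen transfer.

Step 21
Reactants: 26 [(2R,3R)-2-({[tert-butyl(dimethyl)silyl]oxy}methyl)-3-methyloxiran-2-yl]methanol
Product: 28 (2R,3R)-2-({[tert-butyl(dimethyl)silyl]oxy}methyl)-3-methyloxirane-2-carboxylic acid, via epoxy aldehyde 27 (not isolated)
Conditions: TEMPO (0.2 equiv), PhI(OAc)2 (2.2 equiv), MeCN/H2O (1:1), rt
Reagents that add atoms: water, O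
Why: Nitroxyl-catalysed oxidation in aqueous acetonitrile takes the primary alcohol through the aldehyde hydrate to the acid under conditions that should leave the epoxide and the silyl ether intact.

Step 22
Reactants: 28 (2R,3R)-2-({[tert-butyl(dimethyl)silyl]oxy}methyl)-3-methyloxirane-2-carboxylic acid; 20 (3aR,4R,6Z,8S,10E,11aR)-8-{[tert-butyl(dimethyl)silyl]oxy}-4-hydroxy-6,10-dimethyl-3-methylidene-3a,4,5,8,9,11a-hexahydrocyclodeca[b]furan-2(3H)-one
Product: 30 (3aR,4R,6Z,8S,10E,11aR)-8-{[tert-butyl(dimethyl)silyl]oxy}-6,10-dimethyl-3-methylidene-2-oxo-2,3,3a,4,5,8,9,11a-octahydrocyclodeca[b]furan-4-yl (2R,3R)-2-({[tert-butyl(dimethyl)silyl]oxy}methyl)-3-methyloxirane-2-carboxylate, via mixed anhydride 29 (not isolated)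
Conditions: 2,4,6-trichlorobenzoyl chloride, Et3N, toluene, rt; then 20, DMAP, toluene, rt
Reagents that add atoms: none
Why: Yamaguchi esterification through the mixed 2,4,6-trichlorobenzoic anhydride and DMAP should acylate the hindered C8 hydroxyl, the only free hydroxyl, with retention at C8.

Step 23
Reactants: 30 (3aR,4R,6Z,8S,10E,11aR)-8-{[tert-butyl(dimethyl)silyl]oxy}-6,10-dimethyl-3-methylidene-2-oxo-2,3,3a,4,5,8,9,11a-octahydrocyclodeca[b]furan-4-yl (2R,3R)-2-({[tert-butyl(dimethyl)silyl]oxy}methyl)-3-methyloxirane-2-carboxylate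
Product: 31 (3aR,4R,6Z,8S,10E,11aR)-8-hydroxy-6,10-dimethyl-3-methylidene-2-oxo-2,3,3a,4,5,8,9,11a-octahydrocyclodeca[b]furan-4-yl (2R,3R)-2-(hydroxymethyl)-3-methyloxirane-2-carboxylate
Conditions: HF·pyridine, pyridine, THF, 0 °C to rt
Reagents that add atoms: none
Why: Buffered fluoride-driven desilylation should cleave both tert-butyldimethylsilyl ethers without opening the electron-poor oxirane or adding to the α-methylene lactone.

**Compound list**
1 | (R)-epichlorohydrin, (2R)-2-(chloromethyl)oxirane | ClC[C@H]1CO1 | starting material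
2 | (2R)-1-chloro-5-(trimethylsilyl)pent-4-yn-2-ol | C[Si](C)(C)C#CC[C@@H](O)CCl | intermediate
3 | (2R)-2-[3-(trimethylsilyl)prop-2-yn-1-yl]oxirane | C[Si](C)(C)C#CC[C@@H]1CO1 | intermediate
4 | (3R)-6-(trimethylsilyl)hex-1-en-5-yn-3-ol | C[Si](C)(C)C#CC[C@@H](O)C=C | intermediate
5 | triethyl{[(3R)-6-(trimethylsilyl)hex-1-en-5-yn-3-yl]oxy}silane | C[Si](C)(C)C#CC[C@@H](O[Si](CC)(CC)CC)C=C | intermediate
6 | triethyl{[(3R)-hex-1-en-5-yn-3-yl]oxy}silane | C#CC[C@@H](O[Si](CC)(CC)CC)C=C | intermediate
7 | lithium acetylide of 6, [(4R)-4-[(triethylsilyl)oxy]hex-5-en-1-yn-1-yl]lithium | [Li]C#CC[C@@H](O[Si](CC)(CC)CC)C=C | intermediate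
8 | methyl (5R)-5-[(triethylsilyl)oxy]hept-6-en-2-ynoate | COC(=O)C#CC[C@@H](O[Si](CC)(CC)CC)C=C | intermediate
9 | methyl (2Z,5R)-3-methyl-5-[(triethylsilyl)oxy]hepta-2,6-dienoate | COC(=O)/C=C(/C)C[C@@H](O[Si](CC)(CC)CC)C=C | intermediate
10 | (2Z,5R)-3-methyl-5-[(triethylsilyl)oxy]hepta-2,6-dien-1-ol | OC/C=C(/C)C[C@@H](O[Si](CC)(CC)CC)C=C | intermediate
11 | (2Z,5R)-3-methyl-5-[(triethylsilyl)oxy]hepta-2,6-dienal | O=C/C=C(/C)C[C@@H](O[Si](CC)(CC)CC)C=C | intermediate
12 | (4S,5Z,8R)-6-methyl-8-[(triethylsilyl)oxy]deca-5,9-dien-1-yn-4-ol | C#CC[C@H](O)/C=C(/C)C[C@@H](O[Si](CC)(CC)CC)C=C | intermediate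
13 | tert-butyl(dimethyl){[(4S,5Z,8R)-6-methyl-8-[(triethylsilyl)oxy]deca-5,9-dien-1-yn-4-yl]oxy}silane | C#CC[C@H](O[Si](C)(C)C(C)(C)C)/C=C(/C)C[C@@H](O[Si](CC)(CC)CC)C=C | intermediate
14 | dimethyl[(1E,4S,5Z,8R)-4-{[tert-butyl(dimethyl)silyl]oxy}-2,6-dimethyl-8-[(triethylsilyl)oxy]deca-1,5,9-trien-1-yl]alumane | C[Al](C)/C=C(\C)C[C@H](O[Si](C)(C)C(C)(C)C)/C=C(/C)C[C@@H](O[Si](CC)(CC)CC)C=C | intermediate
15 | tert-butyl{[(1E,4S,5Z,8R)-1-iodo-2,6-dimethyl-8-[(triethylsilyl)oxy]deca-1,5,9-trien-4-yl]oxy}dimethylsilane | I/C=C(\C)C[C@H](O[Si](C)(C)C(C)(C)C)/C=C(/C)C[C@@H](O[Si](CC)(CC)CC)C=C | intermediate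
16 | tert-butyl{[(3E,6S,7Z,10R)-4,8-dimethyl-10-[(triethylsilyl)oxy]dodeca-1,3,7,11-tetraen-6-yl]oxy}dimethylsilane | C=C/C=C(\C)C[C@H](O[Si](C)(C)C(C)(C)C)/C=C(/C)C[C@@H](O[Si](CC)(CC)CC)C=C | intermediate
17 | (1E,3Z,5R,7Z,9S)-9-{[tert-butyl(dimethyl)silyl]oxy}-1,7-dimethyl-5-[(triethylsilyl)oxy]cyclodeca-1,3,7-triene | C/C1=C\C=C/[C@H](O[Si](CC)(CC)CC)C/C(C)=C\[C@@H](O[Si](C)(C)C(C)(C)C)C1 | intermediate
18 | (1R,2Z,4E,7S,8Z)-7-{[tert-butyl(dimethyl)silyl]oxy}-5,9-dimethylcyclodeca-2,4,8-trien-1-ol | C/C1=C\C=C/[C@H](O)C/C(C)=C\[C@@H](O[Si](C)(C)C(C)(C)C)C1 | intermediate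
19 | 2-bromoprop-2-enoic acid (2-bromoacrylic acid) | C=C(Br)C(=O)O | starting material
20 | (3aR,4R,6Z,8S,10E,11aR)-8-{[tert-butyl(dimethyl)silyl]oxy}-4-hydroxy-6,10-dimethyl-3-methylidene-3a,4,5,8,9,11a-hexahydrocyclodeca[b]furan-2(3H)-one | C=C1C(=O)O[C@@H]2/C=C(\C)C[C@H](O[Si](C)(C)C(C)(C)C)/C=C(/C)C[C@@H](O)[C@@H]12 | intermediate
21 | (E)-but-2-enal (crotonaldehyde) | C/C=C/C=O | starting material
22 | (Z)-2-iodobut-2-enal | C/C=C(\I)C=O | intermediate
23 | (Z)-2-iodobut-2-en-1-ol | C/C=C(\I)CO | intermediate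
24 | tert-butyl{[(2Z)-2-iodobut-2-en-1-yl]oxy}dimethylsilane | C/C=C(\I)CO[Si](C)(C)C(C)(C)C | intermediate
25 | (2E)-2-({[tert-butyl(dimethyl)silyl]oxy}methyl)but-2-en-1-ol | C/C=C(\CO)CO[Si](C)(C)C(C)(C)C | intermediate
26 | [(2R,3R)-2-({[tert-butyl(dimethyl)silyl]oxy}methyl)-3-methyloxiran-2-yl]methanol | OC[C@]1(CO[Si](C)(C)C(C)(C)C)O[C@@H]1C | intermediate
27 | (2R,3R)-2-({[tert-butyl(dimethyl)silyl]oxy}methyl)-3-methyloxirane-2-carbaldehyde | O=C[C@]1(CO[Si](C)(C)C(C)(C)C)O[C@@H]1C | intermediate
28 | (2R,3R)-2-({[tert-butyl(dimethyl)silyl]oxy}methyl)-3-methyloxirane-2-carboxylic acid | OC(=O)[C@]1(CO[Si](C)(C)C(C)(C)C)O[C@@H]1C | intermediate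
29 | (2R,3R)-2-({[tert-butyl(dimethyl)silyl]oxy}methyl)-3-methyloxirane-2-carboxylic 2,4,6-trichlorobenzoic anhydride | O=C(OC(=O)c1c(Cl)cc(Cl)cc1Cl)[C@]1(CO[Si](C)(C)C(C)(C)C)O[C@@H]1C | intermediate
30 | (3aR,4R,6Z,8S,10E,11aR)-8-{[tert-butyl(dimethyl)silyl]oxy}-6,10-dimethyl-3-methylidene-2-oxo-2,3,3a,4,5,8,9,11a-octahydrocyclodeca[b]furan-4-yl (2R,3R)-2-({[tert-butyl(dimethyl)silyl]oxy}methyl)-3-methyloxirane-2-carboxylate | C=C1C(=O)O[C@@H]2/C=C(\C)C[C@H](O[Si](C)(C)C(C)(C)C)/C=C(/C)C[C@@H](OC(=O)[C@]3(CO[Si](C)(C)C(C)(C)C)O[C@@H]3C)[C@@H]12 | intermediate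
31 | (3aR,4R,6Z,8S,10E,11aR)-8-hydroxy-6,10-dimethyl-3-methylidene-2-oxo-2,3,3a,4,5,8,9,11a-octahydrocyclodeca[b]furan-4-yl (2R,3R)-2-(hydroxymethyl)-3-methyloxirane-2-carboxylate | C=C1C(=O)O[C@@H]2/C=C(\C)C[C@H](O)/C=C(/C)C[C@@H](OC(=O)[C@]3(CO)O[C@@H]3C)[C@@H]12 | target

**Count and risks**
Total step count: 23. Longest linear sequence: 17 steps (steps 1–15, 22 and 23).

Steps most likely to fail:

1. Step 15 (proposed new method). What may go wrong: C–O bond formation on the palladium-bearing face (inner-sphere closure) leading to the cis-fused lactone, delivery of the vinyl group to the other olefin face, or oxidation of the allylic alcohol by the vinylpalladium species. Fallback by known chemistry, setting out from 18: oxidative free-radical carbolactonisation with malonic acid, Mn(OAc)3·2H2O and Cu(OAc)2 in AcOH/KOAc. The malonyl radical adds to C7 of the diene, the allyl radical is oxidised by trivalent manganese and trapped by the carboxyl group at C6, which gives the α-carboxy lactone F1. Decarboxylative Mannich methylenation of F1 (aqueous HCHO, Et2NH, then NaOAc/AcOH) then returns to the route at 20. Diastereomers at C6/C7 would be separated at the stage of F1.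

2. Step 13. What may go wrong: intermolecular metathesis (oligomerisation) outrunning closure of the strained ten-membered ring, or attack of the carbene on the internal olefin of the diene with ring contraction. Fallback, setting out from 15 and omitting step 12: intramolecular Heck reaction (Pd(OAc)2, P(o-tol)3, Ag2CO3, MeCN, high dilution, 70 °C). The alkenylpalladium adds to the terminal carbon of the C8 vinyl group (10-endo) and β-hydride elimination gives the conjugated diene, expected as the less strained 6Z isomer, returning to the route at 17. This fallback makes no new compound (F0).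

3. Step 9. What may go wrong: poor facial selectivity of the catalyst with this β,β-disubstituted (Z)-enal, and acid-promoted Z-to-E isomerisation of the enal before addition. Fallback, setting out from 11: uncatalysed Barbier propargylation (propargyl bromide, Zn, THF/aqueous NH4Cl, 0 °C) should give 12 together with its C4 epimer, (4R,5Z,8R)-6-methyl-8-[(triethylsilyl)oxy]deca-5,9-dien-1-yn-4-ol F2. The two are diastereomers because of the fixed C8 centre and would be separated by chromatography. F2 is recycled by Mitsunobu inversion (4-nitrobenzoic acid, PPh3, DIAD, THF) to the inverted ester, (4S,5Z,8R)-6-methyl-8-[(triethylsilyl)oxy]deca-5,9-dien-1-yn-4-yl 4-nitrobenzoate F3, and methanolysis (K2CO3, MeOH, 0 °C) returns to the route at 12.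

**Further compounds**
F1 | step 15 | (3aR,4R,6Z,8S,10E,11aR)-8-{[tert-butyl(dimethyl)silyl]oxy}-4-hydroxy-6,10-dimethyl-2-oxo-2,3,3a,4,5,8,9,11a-octahydrocyclodeca[b]furan-3-carboxylic acid (both C3 epimers) | OC(=O)C1C(=O)O[C@@H]2/C=C(\C)C[C@H](O[Si](C)(C)C(C)(C)C)/C=C(/C)C[C@@H](O)[C@@H]12
F0 | step 13 | none | none
F2 | step 9 | (4R,5Z,8R)-6-methyl-8-[(triethylsilyl)oxy]deca-5,9-dien-1-yn-4-ol | C#CC[C@@H](O)/C=C(/C)C[C@@H](O[Si](CC)(CC)CC)C=C
F3 | step 9 | (4S,5Z,8R)-6-methyl-8-[(triethylsilyl)oxy]deca-5,9-dien-1-yn-4-yl 4-nitrobenzoate | C#CC[C@H](OC(=O)c1ccc(cc1)[N+](=O)[O-])/C=C(/C)C[C@@H](O[Si](CC)(CC)CC)C=C
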